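Ring C (O1–C2–C3–C4–C4a–C8a) is disconnected into a 1,3-dinucleophile and a 1,3-dielectrophile. The nucleophile is an enantiopure β-hydroxy-α-methoxy benzyl ester that already holds C2, ring B, O1 and C3; the electrophile is 6-fluoro-2,3,4-trimethoxybenzaldehyde (ring A with C4). In one flask the alkoxide displaces fluoride at C8a (SNAr, O1–C8a) and the ester enolate then adds to the formyl group (aldol, C3–C4). The step exploits the ortho relationship of C4 and C8a on ring A: the formyl group is both SNAr activator and aldol acceptor. The C3 ester is a temporary activating group; oxidation at C4 and hydrogenolysis with decarboxylation complete the target.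

Key step: step 7

Remark: atom numbers (O1, C2, C3, C4, C4a, C8a) and ring letters (A, B, C) are those of the flavanone skeleton of the target. Compound 7 is drawn as the syn isomer; its epimer at the ester α-carbon would serve equally, because that carbon is planarised in step 7 and reset in step 9.

Step 1
Reactants: 1 3,5-dihydroxy-4-methoxybenzoic acid
Product: 2 benzyl 3,5-bis(benzyloxy)-4-methoxybenzoate
Conditions: BnBr (3.3 equiv), K2CO3, DMF, 60 °C
Reagents that add atoms: benzyl bromide, BrCc1ccccc1
Why: Williamson-type O-benzylation (SN2 on benzyl bromide) of both phenols and of the carboxylate protects ring B and provides a benzyl ester as acyl donor for step 3; no stereocentre is formed.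

Step 2
Reactants: 3 benzyl alcohol; 4 methoxyacetyl chloride
Product: 5 benzyl 2-methoxyacetate
Conditions: Et3N, DMAP (cat.), CH2Cl2, 0 °C → rt
Reagents that add atoms: none
Why: Nucleophilic acyl substitution (DMAP-catalysed esterification of an acid chloride) gives the enolisable C3 building block as its benzyl ester, chosen so that the ester is removed by hydrogenolysis in step 9; no stereocentre is formed.

Step 3
Reactants: 2 benzyl 3,5-bis(benzyloxy)-4-methoxybenzoate; 5 benzyl 2-methoxyacetate
Product: 6 benzyl 3-[3,5-bis(benzyloxy)-4-methoxyphenyl]-2-methoxy-3-oxopropanoate (racemic)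
Conditions: LiN(SiMe3)2 (2.2 equiv), THF, −78 °C, add 5; then 2, −78 → 0 °C; aq. NH4Cl
Reagents that add atoms: none
Why: Crossed Claisen condensation: the lithium enolate of 5, fully preformed so that no free 5 remains for self-condensation, acylates the non-enolisable aryl ester 2, and deprotonation of the β-keto ester by the second equivalent of base drives the reaction; the α-carbon of 6 is formed racemic and is configurationally labile.

Step 4
Reactants: 6 benzyl 3-[3,5-bis(benzyloxy)-4-methoxyphenyl]-2-methoxy-3-oxopropanoate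
Product: 7 benzyl (2S,3R)-3-[3,5-bis(benzyloxy)-4-methoxyphenyl]-3-hydroxy-2-methoxypropanoate
Conditions: RuCl[(S,S)-TsDPEN](p-cymene) (1 mol %), HCO2H–Et3N (5:2), CH2Cl2, 30 °C
Reagents that add atoms: none
Why: Noyori asymmetric transfer hydrogenation with dynamic kinetic resolution: the α-carbon racemises under the reaction conditions while the (S,S)-catalyst reduces the aryl ketone from one face (aryl group in the usual CH–π position), which is expected to set the carbinol carbon (the future C2) as (R) and to give mainly the syn (2S,3R) isomer.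

Step 5
Reactants: 8 5-bromo-1,2,3-trimethoxybenzene
Product: 10 5-fluoro-1,2,3-trimethoxybenzene, via aryllithium 9 (not isolated)
Conditions: n-BuLi, THF, −78 °C; N-fluorobenzenesulfonimide, −78 °C → rt
Reagents that add atoms: N-fluorobenzenesulfonimide, O=S(=O)(N(F)S(=O)(=O)c1ccccc1)c1ccccc1
Why: Bromine–lithium exchange gives aryllithium 9, and electrophilic fluorination with N-fluorobenzenesulfonimide should put fluorine on the carbon that carried bromine; no stereocentre is formed.

Step 6
Reactants: 10 5-fluoro-1,2,3-trimethoxybenzene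
Product: 12 6-fluoro-2,3,4-trimethoxybenzaldehyde, via aryllithium 11 (not isolated)
Conditions: n-BuLi, THF, −78 °C; DMF, −78 → 0 °C; aq. HCl
Reagents that add atoms: N,N-dimethylformamide, CN(C)C=O
Why: Directed ortho-metalation takes place at the C–H flanked by F and OCH3 (the two such positions of 10 are equivalent), and formylation of aryllithium 11 with DMF gives the aldehyde with fluorine ortho to the formyl group, the low temperature preventing LiF loss to an aryne; no stereocentre is formed.

Step 7
Reactants: 7 benzyl (2S,3R)-3-[3,5-bis(benzyloxy)-4-methoxyphenyl]-3-hydroxy-2-methoxypropanoate; 12 6-fluoro-2,3,4-trimethoxybenzaldehyde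
Product: 14 benzyl (2R)-2-[3,5-bis(benzyloxy)-4-methoxyphenyl]-4-hydroxy-3,5,6,7-tetramethoxy-3,4-dihydro-2H-chromene-3-carboxylate (mixture of C3/C4 diastereomers), via aryl ether aldehyde 13 (not isolated)
Conditions: NaH (1.0 equiv), THF–DMPU, −20 °C; then 12, −20 → 0 °C; then lithium 2,2,6,6-tetramethylpiperidide (1.1 equiv), −78 °C; AcOH, −78 °C
Reagents that add atoms: none
Why: Sodium hydride converts the carbinol of 7 into its alkoxide, which displaces fluoride from 12 by addition–elimination (SNAr; the Meisenheimer adduct is stabilised by the ortho formyl group, and fluoride is the only good nucleofuge on ring A), forming O1–C8a and giving aryl ether 13. Lithium 2,2,6,6-tetramethylpiperidide at −78 °C then removes the proton alpha to the benzyl ester, and the ester enolate adds to the neighbouring aldehyde, forming C3–C4 and closing ring C in a 6-(enolexo)-exo-trig aldol. The closest known reaction type is the one-pot SNAr/aldol annulation of 2-fluorobenzaldehydes with glycolate or thioglycolate esters (benzofuran and benzothiophene syntheses), here extended by one carbon and stopped at the aldol stage. C2 keeps the (R) configuration set in step 4 because none of its bonds is broken; the new centres C3 and C4 are expected as mixtures, which is of no consequence since C4 is oxidised in step 8 and C3 is reset in step 9. The step needs O-arylation before enolate formation, secured by using one equivalent of NaH so that only the alkoxide is present in the first stage, and aldol closure ahead of β-elimination of the aryloxide, secured by the low temperature and the proximity of the formyl group; the C3 ester is the temporary activating group that makes C3 nucleophilic.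

Step 8
Reactants: 14 benzyl (2R)-2-[3,5-bis(benzyloxy)-4-methoxyphenyl]-4-hydroxy-3,5,6,7-tetramethoxy-3,4-dihydro-2H-chromene-3-carboxylate
Product: 15 benzyl (2R)-2-[3,5-bis(benzyloxy)-4-methoxyphenyl]-3,5,6,7-tetramethoxy-4-oxo-3,4-dihydro-2H-chromene-3-carboxylate (C3 epimers)
Conditions: Dess–Martin periodinane, CH2Cl2, rt
Reagents that add atoms: none
Why: Dess–Martin oxidation of the secondary benzylic alcohol gives the aryl ketone under non-basic conditions and removes the C4 stereocentre; C3 is quaternary and cannot enolise, so C2 is not at risk.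

Step 9
Reactants: 15 benzyl (2R)-2-[3,5-bis(benzyloxy)-4-methoxyphenyl]-3,5,6,7-tetramethoxy-4-oxo-3,4-dihydro-2H-chromene-3-carboxylate
Product: 18 (2R,3R)-2-(3,5-dihydroxy-4-methoxyphenyl)-3,5,6,7-tetramethoxy-2,3-dihydro-4H-chromen-4-one, via keto acid 16 (not isolated), via cis epimer 17 (not isolated)
Conditions: H2 (1 atm), Pd/C, EtOAc–AcOH, rt; filter; 60 °C
Reagents that add atoms: none
Why: Hydrogenolysis cleaves the benzyl ester and both aryl benzyl ethers, β-keto acid 16 loses CO2 through its enol, and acid-mediated keto–enol equilibration at C3 (the only enolisable centre) should convert the kinetically formed cis epimer 17 into the 2,3-trans diequatorial (2R,3R) ketone expected to be the thermodynamic isomer, while C2 is untouched because the medium is never basic enough for retro-oxa-Michael ring opening.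

Compound list
1 | 3,5-dihydroxy-4-methoxybenzoic acid | COc1c(O)cc(C(=O)O)cc1O | starting material
2 | benzyl 3,5-bis(benzyloxy)-4-methoxybenzoate | COc1c(OCc2ccccc2)cc(C(=O)OCc2ccccc2)cc1OCc1ccccc1 | intermediate
3 | benzyl alcohol | OCc1ccccc1 | starting material
4 | methoxyacetyl chloride | COCC(=O)Cl | starting material
5 | benzyl 2-methoxyacetate | COCC(=O)OCc1ccccc1 | intermediate
6 | benzyl 3-[3,5-bis(benzyloxy)-4-methoxyphenyl]-2-methoxy-3-oxopropanoate (racemic) | COC(C(=O)OCc1ccccc1)C(=O)c1cc(OCc2ccccc2)c(OC)c(OCc2ccccc2)c1 | intermediate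
7 | benzyl (2S,3R)-3-[3,5-bis(benzyloxy)-4-methoxyphenyl]-3-hydroxy-2-methoxypropanoate | O=C(OCc1ccccc1)[C@@H](OC)[C@H](O)c1cc(OCc2ccccc2)c(OC)c(OCc2ccccc2)c1 | intermediate
8 | 5-bromo-1,2,3-trimethoxybenzene | COc1cc(Br)cc(OC)c1OC | starting material
9 | (3,4,5-trimethoxyphenyl)lithium | [Li]c1cc(OC)c(OC)c(OC)c1 | intermediate (not isolated)
10 | 5-fluoro-1,2,3-trimethoxybenzene | COc1cc(F)cc(OC)c1OC | intermediate
11 | (6-fluoro-2,3,4-trimethoxyphenyl)lithium | [Li]c1c(F)cc(OC)c(OC)c1OC | intermediate (not isolated)
12 | 6-fluoro-2,3,4-trimethoxybenzaldehyde | COc1cc(F)c(C=O)c(OC)c1OC | intermediate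
13 | benzyl (2S,3R)-3-[3,5-bis(benzyloxy)-4-methoxyphenyl]-3-(2-formyl-3,4,5-trimethoxyphenoxy)-2-methoxypropanoate | O=C(OCc1ccccc1)[C@@H](OC)[C@H](Oc1cc(OC)c(OC)c(OC)c1C=O)c1cc(OCc2ccccc2)c(OC)c(OCc2ccccc2)c1 | intermediate (not isolated)
14 | benzyl (2R)-2-[3,5-bis(benzyloxy)-4-methoxyphenyl]-4-hydroxy-3,5,6,7-tetramethoxy-3,4-dihydro-2H-chromene-3-carboxylate (C3 and C4 unassigned, mixture) | COc1cc2c(c(OC)c1OC)C(O)C(OC)(C(=O)OCc1ccccc1)[C@@H](c1cc(OCc3ccccc3)c(OC)c(OCc3ccccc3)c1)O2 | intermediate
15 | benzyl (2R)-2-[3,5-bis(benzyloxy)-4-methoxyphenyl]-3,5,6,7-tetramethoxy-4-oxo-3,4-dihydro-2H-chromene-3-carboxylate (C3 unassigned, mixture) | COc1cc2c(c(OC)c1OC)C(=O)C(OC)(C(=O)OCc1ccccc1)[C@@H](c1cc(OCc3ccccc3)c(OC)c(OCc3ccccc3)c1)O2 | intermediate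
16 | (2R)-2-(3,5-dihydroxy-4-methoxyphenyl)-3,5,6,7-tetramethoxy-4-oxo-3,4-dihydro-2H-chromene-3-carboxylic acid (C3 unassigned) | COc1cc2c(c(OC)c1OC)C(=O)C(OC)(C(=O)O)[C@@H](c1cc(O)c(OC)c(O)c1)O2 | intermediate (not isolated)
17 | (2R,3S)-2-(3,5-dihydroxy-4-methoxyphenyl)-3,5,6,7-tetramethoxy-2,3-dihydro-4H-chromen-4-one (2,3-cis) | COc1cc2c(c(OC)c1OC)C(=O)[C@@H](OC)[C@@H](c1cc(O)c(OC)c(O)c1)O2 | intermediate (not isolated)
18 | (2R,3R)-2-(3,5-dihydroxy-4-methoxyphenyl)-3,5,6,7-tetramethoxy-2,3-dihydro-4H-chromen-4-one (2,3-trans) | COc1cc2c(c(OC)c1OC)C(=O)[C@H](OC)[C@@H](c1cc(O)c(OC)c(O)c1)O2 | target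

Total step count: 9. Longest linear sequence: 6 steps (1, 3, 4, 7, 8, 9).

Steps most likely to fail

Step 7. The sodium alkoxide of 7 can fragment by retro-aldol cleavage, or dehydrate, before the SNAr is complete. In the second stage, β-elimination of the aryloxide from the ester enolate can outrun the aldol closure. Both processes lose material, and the first can erode the configurational purity at the carbinol centre. The fallback reverses the order of the two bond formations and replaces the SNAr by a palladium-catalysed etherification; it sets out from 7 and 8. Rieche formylation of 8 (Cl2CHOCH3, TiCl4, CH2Cl2, 0 °C) should give 6-bromo-2,3,4-trimethoxybenzaldehyde F1. The dianion of 7 (LiN(iPr)2, 2.2 equiv, THF, −78 → −40 °C, Fráter–Seebach conditions) is then added to F1 at −78 °C to give the aldol diol benzyl (3R)-3-[3,5-bis(benzyloxy)-4-methoxyphenyl]-2-[(6-bromo-2,3,4-trimethoxyphenyl)(hydroxy)methyl]-3-hydroxy-2-methoxypropanoate F2. Intramolecular C–O coupling of the benzylic hydroxyl next to ring B with the aryl bromide (Pd(OAc)2, 2-(di-tert-butylphosphino)-1,1'-binaphthyl, Cs2CO3, toluene, 70 °C; only the six-membered closure is geometrically possible) comes back to the route at 14.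

Step 9. Ketonisation of the enol after decarboxylation is kinetically controlled and may favour the 2,3-cis epimer. The acid-mediated equilibration toward trans may be slow or incomplete, and forcing it risks opening of ring C. The fallback sets C3 by a reagent-controlled protonation on the protected ketone instead of by equilibration; it sets out from 15. Hydrogenolysis of the benzyl ester alone (H2, Pd/C, pyridine as selective poison against aryl benzyl ether cleavage, EtOAc) followed by decarboxylation should give (2R)-2-[3,5-bis(benzyloxy)-4-methoxyphenyl]-3,5,6,7-tetramethoxy-2,3-dihydro-4H-chromen-4-one F3 as C3 epimers. Soft enolisation (Me3SiOSO2CF3, Et3N, CH2Cl2, 0 °C) gives the silyl enol ether {[(2R)-2-[3,5-bis(benzyloxy)-4-methoxyphenyl]-3,5,6,7-tetramethoxy-2H-chromen-4-yl]oxy}trimethylsilane F4. Protonation with the BINOL–SnCl4 Lewis-acid-assisted Brønsted acid (toluene, −78 °C; the BINOL enantiomer matched to C2 is chosen by trying both) should give (2R,3R)-2-[3,5-bis(benzyloxy)-4-methoxyphenyl]-3,5,6,7-tetramethoxy-2,3-dihydro-4H-chromen-4-one F5 under kinetic control. Hydrogenolysis of the two benzyl ethers (H2, Pd/C, EtOAc) comes back to the route at 18.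

Step 5. Electron transfer from the aryllithium to N-fluorobenzenesulfonimide and sulfonyl transfer can compete with fluorine transfer, so that protodebromination and sulfone formation consume the aryllithium. The fallback is a Balz–Schiemann fluorination; it sets out from 8. Palladium-catalysed amination with LiN(SiMe3)2 as ammonia equivalent (Pd2(dba)3, P(t-Bu)3, toluene; then aq. HCl) gives 3,4,5-trimethoxyaniline F6, which can also be purchased. Diazotisation (NaNO2, HBF4, H2O, 0 °C) gives 3,4,5-trimethoxybenzenediazonium tetrafluoroborate F7, and thermolysis of the dry salt comes back to the route at 10.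

Further compounds
F1 | step 7 | 6-bromo-2,3,4-trimethoxybenzaldehyde | COc1cc(Br)c(C=O)c(OC)c1OC
F2 | step 7 | benzyl (3R)-3-[3,5-bis(benzyloxy)-4-methoxyphenyl]-2-[(6-bromo-2,3,4-trimethoxyphenyl)(hydroxy)methyl]-3-hydroxy-2-methoxypropanoate (other two centres unassigned) | COc1cc(Br)c(C(O)C(OC)(C(=O)OCc2ccccc2)[C@H](O)c2cc(OCc3ccccc3)c(OC)c(OCc3ccccc3)c2)c(OC)c1OC
F3 | step 9 | (2R)-2-[3,5-bis(benzyloxy)-4-methoxyphenyl]-3,5,6,7-tetramethoxy-2,3-dihydro-4H-chromen-4-one (C3 epimers) | COc1cc2c(c(OC)c1OC)C(=O)C(OC)[C@@H](c1cc(OCc3ccccc3)c(OC)c(OCc3ccccc3)c1)O2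
F4 | step 9 | {[(2R)-2-[3,5-bis(benzyloxy)-4-methoxyphenyl]-3,5,6,7-tetramethoxy-2H-chromen-4-yl]oxy}trimethylsilane | COc1cc2c(c(OC)c1OC)C(O[Si](C)(C)C)=C(OC)[C@@H](c1cc(OCc3ccccc3)c(OC)c(OCc3ccccc3)c1)O2
F5 | step 9 | (2R,3R)-2-[3,5-bis(benzyloxy)-4-methoxyphenyl]-3,5,6,7-tetramethoxy-2,3-dihydro-4H-chromen-4-one | COc1cc2c(c(OC)c1OC)C(=O)[C@H](OC)[C@@H](c1cc(OCc3ccccc3)c(OC)c(OCc3ccccc3)c1)O2
F6 | step 5 | 3,4,5-trimethoxyaniline | COc1cc(N)cc(OC)c1OC
F7 | step 5 | 3,4,5-trimethoxybenzenediazonium tetrafluoroborate | COc1cc([N+]#N)cc(OC)c1OC.F[B-](F)(F)F
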